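**Retrosynthetic overview**
- The strategy rests on one feature: ring C together with C7, C8 and C9 of ring B is a 4-hydroxyphenylpropane unit, the carbon skeleton of L-tyrosine (alpha carbon = C8, phenol oxygen O4C para to C7).
- Ring B is disconnected at O3A–C7: the C7 methylene is oxidised to a p-quinone methide and trapped by the ring A phenol. The O4A–C8 ether comes from a Mitsunobu inversion of the tyrosine-derived secondary alcohol by the 4-OH of 3,4-dihydroxybenzaldehyde.
- Ring D is built afterwards on the freed O4C phenol and the ortho bromine of ring C: O4C–C7' by SN2 opening of a Sharpless epoxide made from caffeic acid (ring E), then O3C–C8' by palladium-catalysed C–O coupling (cis).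
- Ring order: rings A, C and E are bought arenes, then ring B, then ring D; the enal is installed by Wittig homologation before global deprotection.

Key step: step 7

Remark: locants are the neolignan ones. Ring A carries the formyl/propenal group, C7–C9 belong to ring B, ring C is the central arene, C7'–C9' belong to ring D, ring E is the catechol. O3A/O4A and O3C/O4C are the oxygens meta/para to the side chain on rings A and C. The target is (7S,8S,7'R,8'S): trans ring B, cis ring D.

**Step 1**
Reactants: 1 L-tyrosine
Product: 2 3-bromo-L-tyrosine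
Conditions: DMSO (1.1 equiv), 48% aq. HBr, AcOH, 65 °C; then neutralise to pH 5–6
Reagents that add atoms: hydrogen bromide, Br
Why: Electrophilic aromatic bromination by Br2 generated in situ from HBr and DMSO; the para position is blocked, one equivalent of oxidant should stop at the mono-ortho-bromide, and the stereocentre is not touched.

**Step 2**
Reactants: 2 3-bromo-L-tyrosine
Product: 5 (S)-3-(3-bromo-4-hydroxyphenyl)-2-hydroxypropanoic acid, via diazonium carboxylate 3 (not isolated), via alpha-lactone 4 (not isolated)
Conditions: NaNO2 (1.5 equiv), 1 M aq. H2SO4, 0 °C to rt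
Reagents that add atoms: water, O
Why: Diazotisation–hydrolysis of an alpha-amino acid; the carboxylate displaces N2 with inversion to give alpha-lactone 4 and water opens it with a second inversion, so the S configuration should be retained (neighbouring-group participation).

**Step 3**
Reactants: 5 (S)-3-(3-bromo-4-hydroxyphenyl)-2-hydroxypropanoic acid
Product: 6 (S)-3-(3-bromo-4-hydroxyphenyl)propane-1,2-diol
Conditions: BH3·SMe2 (4 equiv), THF, 0 °C to rt; MeOH quench
Reagents that add atoms: none
Why: Chemoselective borane reduction of the carboxylic acid to the primary alcohol; the aryl bromide is inert and the stereocentre is not involved.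

**Step 4**
Reactants: 6 (S)-3-(3-bromo-4-hydroxyphenyl)propane-1,2-diol
Product: 7 (S)-1-[3-bromo-4-(tert-butyldimethylsilyloxy)phenyl]-3-(tert-butyldimethylsilyloxy)propan-2-ol
Conditions: TBSCl (2.2 equiv), imidazole (4.5 equiv), DMF, 0 °C
Reagents that add atoms: tert-butyldimethylsilyl chloride, CC(C)(C)[Si](C)(C)Cl
Why: Silyl ether formation; the acidic phenol and the primary alcohol should be silylated much faster than the flanked secondary alcohol, which stays free for the next step.

**Step 5**
Reactants: 7 (S)-bis-silyl alcohol; 8 3,4-dihydroxybenzaldehyde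
Product: 9 (R)-4-({1-[3-bromo-4-(tert-butyldimethylsilyloxy)phenyl]-3-(tert-butyldimethylsilyloxy)propan-2-yl}oxy)-3-hydroxybenzaldehyde
Conditions: 8 (1.5 equiv), PPh3 (1.5 equiv), DIAD (1.5 equiv), THF, 0 °C to rt
Reagents that add atoms: none
Why: Mitsunobu etherification with inversion at C8 (S alcohol to R aryl ether); the 4-OH para to the formyl group is the more acidic phenol of 8 (the same bias that gives 4-O-alkylation under base), so it should be the one deprotonated by the betaine and alkylated.

**Step 6**
Reactants: 9 Mitsunobu ether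
Product: 10 (R)-4-{[1-(3-bromo-4-hydroxyphenyl)-3-(tert-butyldimethylsilyloxy)propan-2-yl]oxy}-3-hydroxybenzaldehyde
Conditions: KHF2 (2.5 equiv), MeOH, rt
Reagents that add atoms: none
Why: Chemoselective cleavage of the phenolic silyl ether by bifluoride; the aryl O–Si bond of the ortho-bromophenol should cleave at room temperature while the primary alkyl silyl ether is kept.

**Step 7**
Reactants: 10 tyrosine-derived aryl ether with free ring A and ring C phenols
Product: 12 (2S,3S)-3-(3-bromo-4-hydroxyphenyl)-2-[(tert-butyldimethylsilyloxy)methyl]-2,3-dihydro-1,4-benzodioxine-6-carbaldehyde (trans ring A–B–C aldehyde; 7S,8S), via p-quinone methide 11 (not isolated)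
Conditions: DDQ (1.05 equiv, portionwise), 1,4-dioxane, 20 °C, dark; filter DDQH2, aq. NaHCO3 wash
Reagents that add atoms: none
Why: DDQ should abstract hydride from the C7 methylene para to the free O4C–H of ring C and give p-quinone methide 11, whose exocyclic carbon C7 is attacked by the ring A phenol O3A in a 6-exo-trig oxa-conjugate (1,6-) addition that rearomatises ring C and closes ring B. The closest known reactions are the DDQ-mediated oxidative cyclisations of 2-hydroxyphenyl-tethered 4-oxygenated arylalkanes to flavans and the phenol trapping of beta-aryloxy quinone methides that closes 1,4-benzodioxanes in oxidative catechol couplings. The new stereocentre C7 is controlled by C8: allylic 1,3-strain in 11 places C8–H in the plane of the methide, so the tethered O3A adds to the face anti to the CH2OTBS group through a chair-like transition state with aryl and CH2OTBS both equatorial (7S,8S, trans). Because ring C keeps its free para-phenol, ring B can reopen to 11 through the phenoxide (bicarbonate work-up, base of step 12), so a minor cis isomer should drain to the diequatorial trans ring. The step needs oxidation of ring C only, no second oxidation, and no tautomerisation of 11 to the styrene by loss of the C8 proton: the formyl group makes the ring A phenol a poor DDQ substrate, C7 is the only benzylic C–H para to a free phenol, one equivalent of oxidant is used, and the six-membered intramolecular trapping should outrun proton loss.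

**Step 8**
Reactants: 13 caffeic acid
Product: 14 methoxymethyl (E)-3-[3,4-bis(methoxymethoxy)phenyl]prop-2-enoate
Conditions: MOMCl (3.6 equiv), iPr2NEt (4.5 equiv), CH2Cl2, 0 °C to rt
Reagents that add atoms: chloromethyl methyl ether, COCCl
Why: O-Alkylation with MOMCl; both phenols become MOM ethers and the carboxylate becomes the MOM ester in one operation.

**Step 9**
Reactants: 14 tris-MOM caffeate
Product: 15 (E)-3-[3,4-bis(methoxymethoxy)phenyl]prop-2-en-1-ol
Conditions: iBu2AlH (DIBAL-H, 2.5 equiv), CH2Cl2, −78 °C; aq. KNaC4H4O6 work-up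
Reagents that add atoms: none
Why: 1,2-Reduction of the cinnamate ester by iBu2AlH should give the E-allylic alcohol without touching the alkene or the aryl MOM ethers.

**Step 10**
Reactants: 15 bis-MOM caffeyl alcohol
Product: 16 [(2S,3S)-3-[3,4-bis(methoxymethoxy)phenyl]oxiran-2-yl]methanol
Conditions: Ti(OiPr)4 (10 mol%), L-(+)-diisopropyl tartrate (12 mol%), tBuOOH (2 equiv), 4 Å molecular sieves, CH2Cl2, −20 °C; aq. NaOH/brine work-up
Reagents that add atoms: tert-butyl hydroperoxide, CC(C)(C)OO
Why: Sharpless asymmetric epoxidation; L-(+)-tartrate should give the (2S,3S)-epoxy alcohol from the E-allylic alcohol, which sets C8' (kept later) and the C7' centre that is inverted in step 12.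

**Step 11**
Reactants: 16 (2S,3S)-epoxy alcohol
Product: 17 tert-butyl{[(2S,3S)-3-[3,4-bis(methoxymethoxy)phenyl]oxiran-2-yl]methoxy}dimethylsilane
Conditions: TBSCl (1.2 equiv), imidazole (2.5 equiv), CH2Cl2, 0 °C
Reagents that add atoms: tert-butyldimethylsilyl chloride, CC(C)(C)[Si](C)(C)Cl
Why: Silylation of the primary alcohol under buffered basic conditions; the protected epoxide cannot undergo Payne rearrangement in step 12 and C9' is already masked.

**Step 12**
Reactants: 12 trans ring A–B–C phenol; 17 silyl-protected (2S,3S)-epoxide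
Product: 18 (2S,3S)-3-{3-bromo-4-[(1R,2S)-1-[3,4-bis(methoxymethoxy)phenyl]-3-(tert-butyldimethylsilyloxy)-2-hydroxypropoxy]phenyl}-2-[(tert-butyldimethylsilyloxy)methyl]-2,3-dihydro-1,4-benzodioxine-6-carbaldehyde (erythro; 7'R,8'S)
Conditions: 17 (1.5 equiv), Cs2CO3 (1.5 equiv), DMF, 70 °C
Reagents that add atoms: none
Why: SN2 opening of an aryl-substituted epoxide by a phenoxide at the benzylic carbon C7', which is activated by electron-rich ring E while C8' is deactivated by its adjacent C–O bond; inversion at C7' should give the erythro (7'R,8'S) alcohol, C8' being untouched.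

**Step 13**
Reactants: 18 erythro bromo alcohol
Product: 19 (2S,3S)-3-[(2R,3S)-2-[3,4-bis(methoxymethoxy)phenyl]-3-[(tert-butyldimethylsilyloxy)methyl]-2,3-dihydro-1,4-benzodioxin-6-yl]-2-[(tert-butyldimethylsilyloxy)methyl]-2,3-dihydro-1,4-benzodioxine-6-carbaldehyde
Conditions: Pd(OAc)2 (5 mol%), 2-(di-tert-butylphosphino)-1,1'-binaphthyl (7.5 mol%), Cs2CO3 (1.5 equiv), toluene, 70 °C
Reagents that add atoms: none
Why: Palladium-catalysed intramolecular C–O coupling of a secondary alcohol with an aryl bromide (Buchwald-type etherification; the bulky di-tert-butylbiarylphosphine suppresses beta-hydride elimination); the C8'–O bond is not broken, so the erythro alcohol should give cis ring D (7'R,8'S).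

**Step 14**
Reactants: 19 pentacyclic aldehyde
Product: 20 (2E)-3-{(2S,3S)-3-[(2R,3S)-2-[3,4-bis(methoxymethoxy)phenyl]-3-[(tert-butyldimethylsilyloxy)methyl]-2,3-dihydro-1,4-benzodioxin-6-yl]-2-[(tert-butyldimethylsilyloxy)methyl]-2,3-dihydro-1,4-benzodioxin-6-yl}prop-2-enal
Conditions: Ph3P=CHCHO (1.3 equiv), toluene, 80 °C
Reagents that add atoms: (triphenylphosphoranylidene)acetaldehyde, O=CC=P(c1ccccc1)(c1ccccc1)c1ccccc1
Why: Wittig reaction with the stabilised formylmethylene ylide should give the E-enal by two-carbon homologation; the enal product is less electrophilic than the aryl aldehyde, so a small excess of ylide limits dienal formation.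

**Step 15**
Reactants: 20 protected enal
Product: 21 CNP0302404.1, (2E)-3-{(2S,3S)-3-[(2R,3S)-2-(3,4-dihydroxyphenyl)-3-(hydroxymethyl)-2,3-dihydro-1,4-benzodioxin-6-yl]-2-(hydroxymethyl)-2,3-dihydro-1,4-benzodioxin-6-yl}prop-2-enal
Conditions: 3 M aq. HCl/THF (1:3), 40 °C, argon
Reagents that add atoms: none
Why: Acid hydrolysis of the two primary silyl ethers and the two aryl MOM acetals in one operation; the aqueous, alcohol-free medium avoids acetal formation at the enal and the mild temperature should keep the cis benzylic ether of ring D from ionising.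

**Compound list**
1 | L-tyrosine | N[C@@H](Cc1ccc(O)cc1)C(=O)O | starting material
2 | 3-bromo-L-tyrosine | N[C@@H](Cc1ccc(O)c(Br)c1)C(=O)O | intermediate
3 | diazonium carboxylate of 2 (S) | [O-]C(=O)[C@H](Cc1ccc(O)c(Br)c1)[N+]#N | intermediate (not isolated)
4 | alpha-lactone, (R)-3-(3-bromo-4-hydroxybenzyl)oxiran-2-one | O=C1O[C@@H]1Cc1ccc(O)c(Br)c1 | intermediate (not isolated)
5 | (S)-3-(3-bromo-4-hydroxyphenyl)-2-hydroxypropanoic acid | O[C@@H](Cc1ccc(O)c(Br)c1)C(=O)O | intermediate
6 | (S)-3-(3-bromo-4-hydroxyphenyl)propane-1,2-diol | OC[C@@H](O)Cc1ccc(O)c(Br)c1 | intermediate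
7 | (S)-1-[3-bromo-4-(tert-butyldimethylsilyloxy)phenyl]-3-(tert-butyldimethylsilyloxy)propan-2-ol | CC(C)(C)[Si](C)(C)OC[C@@H](O)Cc1ccc(O[Si](C)(C)C(C)(C)C)c(Br)c1 | intermediate
8 | 3,4-dihydroxybenzaldehyde | O=Cc1ccc(O)c(O)c1 | starting material
9 | (R)-4-({1-[3-bromo-4-(tert-butyldimethylsilyloxy)phenyl]-3-(tert-butyldimethylsilyloxy)propan-2-yl}oxy)-3-hydroxybenzaldehyde | O=Cc1ccc(O[C@@H](CO[Si](C)(C)C(C)(C)C)Cc2ccc(O[Si](C)(C)C(C)(C)C)c(Br)c2)c(O)c1 | intermediate
10 | (R)-4-{[1-(3-bromo-4-hydroxyphenyl)-3-(tert-butyldimethylsilyloxy)propan-2-yl]oxy}-3-hydroxybenzaldehyde (key-step precursor) | O=Cc1ccc(O[C@@H](CO[Si](C)(C)C(C)(C)C)Cc2ccc(O)c(Br)c2)c(O)c1 | intermediate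
11 | p-quinone methide of 10 (C7=C1 of ring C, either geometry; C8 R) | O=Cc1ccc(O[C@@H](CO[Si](C)(C)C(C)(C)C)C=C2C=CC(=O)C(Br)=C2)c(O)c1 | intermediate (not isolated)
12 | (2S,3S)-3-(3-bromo-4-hydroxyphenyl)-2-[(tert-butyldimethylsilyloxy)methyl]-2,3-dihydro-1,4-benzodioxine-6-carbaldehyde (key-step product, 7S,8S trans) | O=Cc1ccc2c(c1)O[C@@H](c1ccc(O)c(Br)c1)[C@H](CO[Si](C)(C)C(C)(C)C)O2 | intermediate
13 | caffeic acid | OC(=O)/C=C/c1ccc(O)c(O)c1 | starting material
14 | methoxymethyl (E)-3-[3,4-bis(methoxymethoxy)phenyl]prop-2-enoate | COCOC(=O)/C=C/c1ccc(OCOC)c(OCOC)c1 | intermediate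
15 | (E)-3-[3,4-bis(methoxymethoxy)phenyl]prop-2-en-1-ol | OC/C=C/c1ccc(OCOC)c(OCOC)c1 | intermediate
16 | [(2S,3S)-3-[3,4-bis(methoxymethoxy)phenyl]oxiran-2-yl]methanol | OC[C@@H]1O[C@H]1c1ccc(OCOC)c(OCOC)c1 | intermediate
17 | tert-butyl{[(2S,3S)-3-[3,4-bis(methoxymethoxy)phenyl]oxiran-2-yl]methoxy}dimethylsilane | CC(C)(C)[Si](C)(C)OC[C@@H]1O[C@H]1c1ccc(OCOC)c(OCOC)c1 | intermediate
18 | erythro (7'R,8'S) hydroxy ether, ring C bromide (name as in step 12) | O=Cc1ccc2c(c1)O[C@@H](c1ccc(O[C@H](c3ccc(OCOC)c(OCOC)c3)[C@@H](O)CO[Si](C)(C)C(C)(C)C)c(Br)c1)[C@H](CO[Si](C)(C)C(C)(C)C)O2 | intermediate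
19 | protected pentacyclic aldehyde, trans ring B, cis ring D (name as in step 13) | O=Cc1ccc2c(c1)O[C@@H](c1ccc3c(c1)O[C@@H](CO[Si](C)(C)C(C)(C)C)[C@@H](c1ccc(OCOC)c(OCOC)c1)O3)[C@H](CO[Si](C)(C)C(C)(C)C)O2 | intermediate
20 | protected (E)-enal (name as in step 14) | O=C/C=C/c1ccc2c(c1)O[C@@H](c1ccc3c(c1)O[C@@H](CO[Si](C)(C)C(C)(C)C)[C@@H](c1ccc(OCOC)c(OCOC)c1)O3)[C@H](CO[Si](C)(C)C(C)(C)C)O2 | intermediate
21 | CNP0302404.1 (7S,8S,7'R,8'S) | O=C/C=C/c1ccc2c(c1)O[C@@H](c1ccc3c(c1)O[C@@H](CO)[C@@H](c1ccc(O)c(O)c1)O3)[C@H](CO)O2 | target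

**Step count**
Total: 15 steps. Longest linear sequence: 11 steps (steps 1–7, then 12–15); steps 8–11 form the convergent epoxide branch.

**Steps most likely to fail**

Step 7. The product still carries a free para-phenol and a now ether-activated C7–H, so a second hydride abstraction may compete. Quinone methide 11 may also lose the C8 proton and tautomerise to the styrenyl enol ether, which erases C8. The bromine-deactivated phenol may be oxidised only sluggishly. The fallback leaves C–H oxidation by a quinone and sets out from 9. The ring A phenol would be silylated (TBSCl, imidazole, DMF) to the tris-silyl ether F1. Wohl–Ziegler bromination (NBS, AIBN, PhCF3, 80 °C) at C7, the only benzylic methylene, would give the benzylic bromide F2 as a mixture of C7 epimers; aryl aldehydes are known to survive such brominations. CsF in DMF at 0 °C would then remove both aryl silyl ethers. The ring C phenoxide expels bromide by 1,6-elimination to the same quinone methide 11, and the ring A phenoxide closes ring B under the same C8 control, so both epimers converge. The sequence comes back to the route at 12.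

Step 12. Bimolecular SN2 attack of the hindered ortho-bromophenoxide on a 1,2-disubstituted epoxide may be slow. During prolonged heating with base the phenoxide of 12 can reopen ring B, and the quinone methide may then be lost to intermolecular capture. Partial ionisation of the electron-rich epoxide may also erode inversion at C7'. The fallback sets out from 12 and the free epoxy alcohol 16. Ti(OiPr)4 (1.5 equiv) in CH2Cl2 at rt should deliver the aryloxide to C3 of the epoxy alcohol within the titanium chelate, a hydroxyl-directed opening under non-basic conditions, and give the diol F3. Selective silylation of its primary hydroxyl (TBSCl, imidazole, CH2Cl2, 0 °C) comes back to the route at 18.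

Step 10. The electron-rich arylglycidol may be opened by isopropoxide or tartrate under titanium Lewis acid catalysis during the reaction or work-up, and may decompose on silica. The fallback sets out from 15, which would first be silylated (TBSCl, imidazole) to the allyl silyl ether F4. Shi epoxidation with the L-sorbose-derived enantiomer of the fructose ketone (KHSO5 as Oxone, K2CO3 buffer at pH about 10.5, MeCN/dimethoxymethane/H2O, 0 °C) would then give the protected epoxide directly under basic, Lewis-acid-free conditions. This comes back to the route at 17.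

**Further compounds**
F1 | step 7 | (R)-4-({1-[3-bromo-4-(tert-butyldimethylsilyloxy)phenyl]-3-(tert-butyldimethylsilyloxy)propan-2-yl}oxy)-3-(tert-butyldimethylsilyloxy)benzaldehyde | O=Cc1ccc(O[C@@H](CO[Si](C)(C)C(C)(C)C)Cc2ccc(O[Si](C)(C)C(C)(C)C)c(Br)c2)c(O[Si](C)(C)C(C)(C)C)c1
F2 | step 7 | C7 bromide of F1 (both C7 epimers) | O=Cc1ccc(O[C@@H](CO[Si](C)(C)C(C)(C)C)C(Br)c2ccc(O[Si](C)(C)C(C)(C)C)c(Br)c2)c(O[Si](C)(C)C(C)(C)C)c1
F3 | step 12 | erythro (7'R,8'S) C8',C9'-diol corresponding to 18 without the C9' silyl group | O=Cc1ccc2c(c1)O[C@@H](c1ccc(O[C@H](c3ccc(OCOC)c(OCOC)c3)[C@@H](O)CO)c(Br)c1)[C@H](CO[Si](C)(C)C(C)(C)C)O2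
F4 | step 10 | tert-butyl{[(E)-3-[3,4-bis(methoxymethoxy)phenyl]prop-2-en-1-yl]oxy}dimethylsilane | CC(C)(C)[Si](C)(C)OC/C=C/c1ccc(OCOC)c(OCOC)c1
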